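**Plan**

1. Retrosynthesis: C3–Br goes back to a C2=C3 bromoalkene (from the C3 ketone, from a C3 silyl ether) and the oxirane to a C13=C14 alkene. Ring C is cut at C13=C14 (ring-closing metathesis) and O–C15 (allylation of the C8 alcohol), and the side chain at C11–C12 and C12–C13.
2. Ring B carries four contiguous stereocentres (C5, C10, C9, C8) in a trans-decalin, with O and methyl on C8 and the C11 carbon on C9. Cutting C5–C10 and C8–C9 therefore opens rings A and B together to a 1,3,9-decatriene: a C5=C6–C7=C8 silyl dienol ether and a C9=C10 enal joined by C1–C4.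
3. The trienal is cut at C6–C7 (palladium coupling of an E-alkenyl iodide with an acetone enolate), C5=C6 (Takai olefination) and C3–C4 (enantioselective tert-prenylation of a C3 aldehyde from methyl geranate).
4. Forward: the chain is assembled C11→C3, then C4–C6, then C7–C8. Rings A and B close together in the cycloaddition; ring C (oxocene) closes last by metathesis, followed by epoxidation and reduction of the bromoalkene.
5. Stereochemistry: C3 from the chiral iridium catalyst; C5, C8, C9, C10 from the cycloaddition (endo formyl, E-enal, 7Z-dienol ether, equatorial C3 silyloxy group in the chair tether); C13/C14 from outer-face epoxidation of the ring Z-alkene; the equatorial C3–Br from hydrogen-atom transfer.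

Key step: step 10

**Conventions and assumptions**

- Labdane numbering is used for ring compounds. β is the face of H5 and H9; the C10 and C8 methyl groups lie on the α face (ent-labdane series). TBS = tert-butyldimethylsilyl.
- Assumption: commercial methyl geranate is taken as the pure (2E)-ester; any (2Z)-ester is removed before step 1.
- Assumption: the (R)-SEGPHOS iridium catalyst is taken to give the (R)-carbinol 5; if the sense is the opposite, (S)-SEGPHOS is used with nothing else changed.

**Route**

Step 1
Reactants: 1 methyl geranate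
Product: 3 methyl (2E)-3-methyl-6-oxohex-2-enoate, via ozonide 2 (not isolated)
Conditions: O3, CH2Cl2, −78 °C (Sudan Red 7B end point); then Me2S, −78 → 23 °C
Reagents that add atoms: ozone [O-][O+]=O
Why: Chemoselective ozonolysis with reductive work-up (Criegee mechanism) should cleave only the electron-rich 6,7-alkene, because the conjugated 2,3-enoate reacts far more slowly with ozone, and the (2E) geometry is untouched.

Step 2
Reactants: 3 methyl (2E)-3-methyl-6-oxohex-2-enoate; 4 3-methylbuta-1,2-diene
Product: 5 methyl (2E,6R)-6-hydroxy-3,7,7-trimethylnona-2,8-dienoate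
Conditions: preformed π-allyl iridium C,O-benzoate complex (5 mol %; from [Ir(cod)Cl]2, (R)-SEGPHOS, 4-cyano-3-nitrobenzoic acid, allyl acetate, Cs2CO3), i-PrOH (2 equiv), PhMe, 50 °C
Reagents that add atoms: none
Why: Iridium-catalysed transfer-hydrogenative carbonyl tert-prenylation: hydrometalation of the allene gives a 1,1-dimethylallyl iridium species that adds to the aldehyde through a closed chair transition state in the chiral ligand pocket, forming C3–C4, the quaternary C4 and the (R)-carbinol at C3 under catalyst control.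

Step 3
Reactants: 5 methyl (2E,6R)-6-hydroxy-3,7,7-trimethylnona-2,8-dienoate
Product: 6 methyl (2E,6R)-6-(TBS-oxy)-3,7,7-trimethylnona-2,8-dienoate
Conditions: TBSOTf, 2,6-lutidine, CH2Cl2, 0 °C
Reagents that add atoms: tert-butyldimethylsilyl triflate CC(C)(C)[Si](C)(C)OS(=O)(=O)C(F)(F)F
Why: Silyl ether protection with a silyl triflate and a hindered pyridine base should silylate the neopentyl secondary alcohol without affecting the enoate or the stereocentre.

Step 4
Reactants: 6 methyl (2E,6R)-6-(TBS-oxy)-3,7,7-trimethylnona-2,8-dienoate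
Product: 8 methyl (2E,6R)-6-(TBS-oxy)-3,7,7-trimethyl-8-oxooct-2-enoate, via diol 7 (not isolated)
Conditions: OsO4 (2 mol %), NaIO4 (4 equiv), 2,6-lutidine, dioxane/H2O 3:1, 23 °C
Reagents that add atoms: osmium tetroxide O=[Os](=O)(=O)=O; sodium periodate [Na+].[O-]I(=O)(=O)=O
Why: Lemieux–Johnson oxidative cleavage: electrophilic OsO4 should dihydroxylate the isolated vinyl group in preference to the electron-poor trisubstituted enoate, and periodate cleaves the diol to the non-enolisable C5 aldehyde.

Step 5
Reactants: 8 methyl (2E,6R)-6-(TBS-oxy)-3,7,7-trimethyl-8-oxooct-2-enoate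
Product: 9 methyl (2E,6R,8E)-6-(TBS-oxy)-9-iodo-3,7,7-trimethylnona-2,8-dienoate
Conditions: CrCl2 (6 equiv), CHI3 (2 equiv), THF/dioxane 1:6, 0 → 23 °C
Reagents that add atoms: iodoform IC(I)I
Why: Takai olefination: the geminal dichromium reagent from iodoform adds to the hindered aldehyde and eliminates to the (E)-alkenyl iodide (C5=C6), and it tolerates the ester and silyl ether.

Step 6
Reactants: 9 methyl (2E,6R,8E)-6-(TBS-oxy)-9-iodo-3,7,7-trimethylnona-2,8-dienoate
Product: 10 methyl (2E,6R,8E)-6-(TBS-oxy)-3,7,7-trimethyl-11-oxododeca-2,8-dienoate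
Conditions: isopropenyl acetate, Bu3SnOMe, PdCl2[P(o-tol)3]2 (3 mol %), PhMe, 90 °C
Reagents that add atoms: isopropenyl acetate CC(=C)OC(C)=O
Why: Kosugi–Migita coupling: the tin enolate of acetone formed in the flask transmetalates to the alkenylpalladium iodide and reductive elimination joins C6 to C7 with retention of the E geometry under neutral conditions, which should leave the β,γ-enone unconjugated.

Step 7
Reactants: 10 methyl (2E,6R,8E)-6-(TBS-oxy)-3,7,7-trimethyl-11-oxododeca-2,8-dienoate
Product: 11 methyl (2E,6R,8E,10Z)-6,11-bis(TBS-oxy)-3,7,7-trimethyldodeca-2,8,10-trienoate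
Conditions: TBSOTf (1.2 equiv), Et3N, CH2Cl2, −78 → 0 °C
Reagents that add atoms: tert-butyldimethylsilyl triflate CC(C)(C)[Si](C)(C)OS(=O)(=O)C(F)(F)F
Why: Soft enolisation: the C7 methylene between carbonyl and vinyl is by far the most acidic site of the silyl-activated ketone, so the conjugated dienol ether should form regioselectively, and allylic 1,3-strain between the C8 methyl and the vinyl group places oxygen cis to C6, giving the (7Z) geometry in labdane numbering.

Step 8
Reactants: 11 methyl (2E,6R,8E,10Z)-6,11-bis(TBS-oxy)-3,7,7-trimethyldodeca-2,8,10-trienoate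
Product: 12 (2E,6R,8E,10Z)-6,11-bis(TBS-oxy)-3,7,7-trimethyldodeca-2,8,10-trien-1-ol
Conditions: i-Bu2AlH (2.3 equiv), CH2Cl2, −78 °C; aq. potassium sodium tartrate
Reagents that add atoms: none
Why: 1,2-Reduction of the conjugated ester by the aluminium hydride gives the allylic alcohol, and silyl ethers and the silyl dienol ether are inert to the hydride and to the neutral tartrate work-up.

Step 9
Reactants: 12 (2E,6R,8E,10Z)-6,11-bis(TBS-oxy)-3,7,7-trimethyldodeca-2,8,10-trien-1-ol
Product: 13 (2E,6R,8E,10Z)-6,11-bis(TBS-oxy)-3,7,7-trimethyldodeca-2,8,10-trienal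
Conditions: activated MnO2 (excess), CH2Cl2, 23 °C
Reagents that add atoms: none
Why: Allylic oxidation with MnO2 is heterogeneous and neutral, so the enal should form with retention of the E geometry and without hydrolysis of the acid-labile dienol ether.

Step 10
Reactants: 13 (2E,6R,8E,10Z)-6,11-bis(TBS-oxy)-3,7,7-trimethyldodeca-2,8,10-trienal
Product: 14 (1S,2S,4aS,6R,8aR)-2,6-bis(TBS-oxy)-2,5,5,8a-tetramethyl-1,2,4a,5,6,7,8,8a-octahydronaphthalene-1-carbaldehyde
Conditions: PhMe (5 mM), BHT (cat.), base-washed sealed tube, 150 °C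
Reagents that add atoms: none
Why: A thermal, concerted but asynchronous [4+2] cycloaddition is expected, in which the tether aligns the large HOMO coefficient of the silyloxy diene at C5 with the large LUMO coefficient of the enal at C10, so C5–C10 forms ahead of C8–C9; the closest known reaction type is the intramolecular Diels–Alder reaction of 1,3,9-decatrienes with a terminally activated E-dienophile, which gives trans-fused decalins. Ring B is closed by the cycloaddition itself as the new cyclohexene, and ring A by the C1–C4 tether folding into a chair-like six-membered array as C5–C10 forms. C5 and C10 follow from the endo position of the formyl group, which with the E-enal puts the C1 arm of the tether exo, so H5 and the C10 methyl end up anti (trans fusion) and the C9 formyl group ends up cis to the C10 methyl. C8 follows from the (7Z) dienol ether, oxygen inside becoming the equatorial β substituent and methyl outside the axial α one. The absolute sense of all four centres comes from C3, whose silyloxy group takes the equatorial position of the chair tether and so selects one diene face. The step needs endo over exo selectivity and one π-face; secondary overlap of the formyl group with the diene, the 4,4-dimethyl group (which favours the folded rotamer) and the equatorial C3 substituent should provide them.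

Step 11
Reactants: 14 octalin aldehyde
Product: 15 (1S,2S,4aS,6R,8aR)-2,6-bis(TBS-oxy)-2,5,5,8a-tetramethyldecahydronaphthalene-1-carbaldehyde
Conditions: H2 (1 atm), 5% Pt/C, EtOAc, NaHCO3 (solid), 23 °C
Reagents that add atoms: none
Why: Heterogeneous hydrogenation saturates the only C=C bond (C6=C7) without creating a stereocentre, and platinum in a buffered medium is chosen to limit alkene migration toward C5 and hydrogenolysis of the allylic tertiary silyl ether.

Step 12
Reactants: 15 decalin aldehyde
Product: 16 (3R,5S,8S,9S,10R)-3,8-bis(TBS-oxy)-4,4,8,10-tetramethyl-9-vinyldecalin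
Conditions: Ph3PCH3Br, KOt-Bu, THF, 0 → 40 °C
Reagents that add atoms: methyltriphenylphosphonium bromide C[P+](c1ccccc1)(c1ccccc1)c1ccccc1.[Br-]
Why: Wittig methylenation with the small unstabilised ylide should outpace deprotonation at C9, and the equatorial C9 substituent is in any case the thermodynamic one, so C9 is retained.

Step 13
Reactants: 16 9-vinyldecalin
Product: 18 (3R,5S,8S,9S,10R)-3,8-bis(TBS-oxy)-4,4,8,10-tetramethyl-9-(3-methylbut-3-enyl)decalin, via B-alkyl-9-BBN adduct 17 (not isolated)
Conditions: 9-BBN dimer, THF, 50 °C; then 2-bromopropene, Pd(dppf)Cl2 (5 mol %), AsPh3, Cs2CO3, DMF/H2O, 50 °C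
Reagents that add atoms: 2-bromopropene CC(Br)=C
Why: Anti-Markovnikov hydroboration of the terminal vinyl group followed by B-alkyl Suzuki–Miyaura coupling installs C13, its methyl and the exocyclic methylene on the C11–C12 chain in one flask.

Step 14
Reactants: 18 bis-silyl ether
Product: 19 (3R,5S,8S,9S,10R)-4,4,8,10-tetramethyl-9-(3-methylbut-3-enyl)decalin-3,8-diol
Conditions: Bu4NF (excess), THF, 65 °C
Reagents that add atoms: none
Why: Fluoride-mediated desilylation removes both silyl ethers (the tertiary one on heating), and the basic medium avoids acid-catalysed addition of the C8 hydroxyl to the 1,1-disubstituted alkene.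

Step 15
Reactants: 19 diol
Product: 20 (5S,8S,9S,10R)-8-hydroxy-4,4,8,10-tetramethyl-9-(3-methylbut-3-enyl)decalin-3-one
Conditions: Dess–Martin periodinane, NaHCO3, CH2Cl2, 23 °C
Reagents that add atoms: none
Why: Dess–Martin oxidation converts the secondary C3 alcohol to the ketone, while the tertiary C8 alcohol cannot be oxidised and the bicarbonate buffer keeps the medium non-acidic.

Step 16
Reactants: 20 hydroxy ketone
Product: 21 C2=C3 enol triflate of 20 (8-hydroxy, 3-trifluoromethanesulfonyloxy-2-ene)
Conditions: KN(SiMe3)2 (2.3 equiv), THF, −78 °C; PhNTf2, −78 → 0 °C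
Reagents that add atoms: N-phenylbis(trifluoromethanesulfonimide) O=S(=O)(N(c1ccccc1)S(=O)(=O)C(F)(F)F)C(F)(F)F
Why: Enol triflate formation is regiospecific because only C2 carries enolisable hydrogens (C4 is quaternary), and the hindered tertiary alkoxide should not react with this mild triflating agent.

Step 17
Reactants: 21 enol triflate
Product: 22 (5S,8S,9S,10R)-3-bromo-4,4,8,10-tetramethyl-9-(3-methylbut-3-enyl)decal-2-en-8-ol
Conditions: Ni(OAc)2·4H2O (10 mol %), 1,5-cyclooctadiene (cat.), Zn (cat.), LiBr, DMA/THF 1:3, 23 °C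
Reagents that add atoms: lithium bromide [Li+].[Br-]
Why: Nickel-catalysed halide exchange of enol triflates (oxidative addition of zerovalent nickel into C–OTf, triflate/bromide exchange, C–Br reductive elimination) should give the alkenyl bromide at room temperature without touching the free alcohol or the isolated alkene.

Step 18
Reactants: 22 bromoalkenyl alcohol
Product: 23 8-O-allyl ether of 22
Conditions: KH, allyl bromide, Bu4NI (cat.), THF/DMF, 0 → 23 °C
Reagents that add atoms: allyl bromide C=CCBr
Why: Williamson etherification of the potassium tertiary alkoxide with the reactive allylic bromide, while the alkenyl bromide has no substitution or elimination pathway under these conditions.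

Step 19
Reactants: 23 allyl ether diene
Product: 24 tricyclic oxocene: ring C closed with a (13Z) C13=C14 alkene, C2=C3 bromoalkene retained
Conditions: second-generation Grubbs catalyst (10 mol %), PhMe (2 mM), 80 °C
Reagents that add atoms: none
Why: Ring-closing metathesis: the catalyst loads on the allyl ether and closes onto the 1,1-disubstituted alkene; the trans-diequatorial attachment at C8 and C9 holds the two arms gauche, which favours eight-membered ring closure, and the ring size enforces the Z alkene.

Step 20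
Reactants: 24 oxocene
Product: 25 (13S,14R)-13,14-epoxide of 24
Conditions: mCPBA, NaHCO3, CH2Cl2, 0 °C
Reagents that add atoms: 3-chloroperoxybenzoic acid OOC(=O)c1cccc(Cl)c1
Why: Prilezhaev epoxidation of the only nucleophilic alkene (the bromoalkene is deactivated); the oxocene should fold its C12–C15 segment toward the β face, away from the axial C8 and C10 methyl groups, so the peracid attacks the exposed outer face, which corresponds to the (13S,14R) epoxide.

Step 21
Reactants: 25 epoxy bromoalkene
Product: 26 target CNP0311742.1, (3R,5S,8S,9S,10R,13S,14R)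
Conditions: Mn(dpm)3 (15 mol %), PhSiH3, t-BuOOH, i-PrOH, 23 °C, degassed
Reagents that add atoms: none
Why: Metal-hydride hydrogen-atom-transfer hydrogenation of a haloalkene: H• adds to C2 to give the α-bromo radical at C3, which should take the second hydrogen from the axial β direction and leave bromine equatorial (3R), the thermodynamically preferred epimer, while the epoxide and ethers are inert.

**Compound list**

1 | methyl (2E)-3,7-dimethylocta-2,6-dienoate (methyl geranate) | COC(=O)/C=C(C)/CCC=C(C)C | starting material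
2 | methyl (2E)-5-(5,5-dimethyl-1,2,4-trioxolan-3-yl)-3-methylpent-2-enoate (ozonide) | COC(=O)/C=C(C)/CCC1OOC(C)(C)O1 | intermediate (not isolated)
3 | methyl (2E)-3-methyl-6-oxohex-2-enoate | COC(=O)/C=C(C)/CCC=O | intermediate
4 | 3-methylbuta-1,2-diene | CC(C)=C=C | starting material
5 | methyl (2E,6R)-6-hydroxy-3,7,7-trimethylnona-2,8-dienoate | COC(=O)/C=C(C)/CC[C@@H](O)C(C)(C)C=C | intermediate
6 | methyl (2E,6R)-6-(TBS-oxy)-3,7,7-trimethylnona-2,8-dienoate | COC(=O)/C=C(C)/CC[C@@H](O[Si](C)(C)C(C)(C)C)C(C)(C)C=C | intermediate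
7 | methyl (2E,6R)-6-(TBS-oxy)-8,9-dihydroxy-3,7,7-trimethylnon-2-enoate (C8 epimers) | COC(=O)/C=C(C)/CC[C@@H](O[Si](C)(C)C(C)(C)C)C(C)(C)C(O)CO | intermediate (not isolated)
8 | methyl (2E,6R)-6-(TBS-oxy)-3,7,7-trimethyl-8-oxooct-2-enoate | COC(=O)/C=C(C)/CC[C@@H](O[Si](C)(C)C(C)(C)C)C(C)(C)C=O | intermediate
9 | methyl (2E,6R,8E)-6-(TBS-oxy)-9-iodo-3,7,7-trimethylnona-2,8-dienoate | COC(=O)/C=C(C)/CC[C@@H](O[Si](C)(C)C(C)(C)C)C(C)(C)/C=C/I | intermediate
10 | methyl (2E,6R,8E)-6-(TBS-oxy)-3,7,7-trimethyl-11-oxododeca-2,8-dienoate | COC(=O)/C=C(C)/CC[C@@H](O[Si](C)(C)C(C)(C)C)C(C)(C)/C=C/CC(C)=O | intermediate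
11 | methyl (2E,6R,8E,10Z)-6,11-bis(TBS-oxy)-3,7,7-trimethyldodeca-2,8,10-trienoate | COC(=O)/C=C(C)/CC[C@@H](O[Si](C)(C)C(C)(C)C)C(C)(C)/C=C/C=C(C)\O[Si](C)(C)C(C)(C)C | intermediate
12 | (2E,6R,8E,10Z)-6,11-bis(TBS-oxy)-3,7,7-trimethyldodeca-2,8,10-trien-1-ol | OC/C=C(C)/CC[C@@H](O[Si](C)(C)C(C)(C)C)C(C)(C)/C=C/C=C(C)\O[Si](C)(C)C(C)(C)C | intermediate
13 | (2E,6R,8E,10Z)-6,11-bis(TBS-oxy)-3,7,7-trimethyldodeca-2,8,10-trienal (cycloaddition precursor) | O=C/C=C(C)/CC[C@@H](O[Si](C)(C)C(C)(C)C)C(C)(C)/C=C/C=C(C)\O[Si](C)(C)C(C)(C)C | intermediate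
14 | (1S,2S,4aS,6R,8aR)-2,6-bis(TBS-oxy)-2,5,5,8a-tetramethyl-1,2,4a,5,6,7,8,8a-octahydronaphthalene-1-carbaldehyde (cycloadduct) | CC1(C)[C@H](O[Si](C)(C)C(C)(C)C)CC[C@]2(C)[C@@H]1C=C[C@](C)(O[Si](C)(C)C(C)(C)C)[C@H]2C=O | intermediate
15 | (1S,2S,4aS,6R,8aR)-2,6-bis(TBS-oxy)-2,5,5,8a-tetramethyldecahydronaphthalene-1-carbaldehyde | CC1(C)[C@H](O[Si](C)(C)C(C)(C)C)CC[C@]2(C)[C@@H]1CC[C@](C)(O[Si](C)(C)C(C)(C)C)[C@H]2C=O | intermediate
16 | (3R,5S,8S,9S,10R)-3,8-bis(TBS-oxy)-4,4,8,10-tetramethyl-9-vinyldecalin | CC1(C)[C@H](O[Si](C)(C)C(C)(C)C)CC[C@]2(C)[C@@H]1CC[C@](C)(O[Si](C)(C)C(C)(C)C)[C@H]2C=C | intermediate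
17 | B-alkyl-9-borabicyclo[3.3.1]nonane from 16 (boron on C12) | CC1(C)[C@H](O[Si](C)(C)C(C)(C)C)CC[C@]2(C)[C@@H]1CC[C@](C)(O[Si](C)(C)C(C)(C)C)[C@H]2CCB1C2CCCC1CCC2 | intermediate (not isolated)
18 | (3R,5S,8S,9S,10R)-3,8-bis(TBS-oxy)-4,4,8,10-tetramethyl-9-(3-methylbut-3-enyl)decalin | CC1(C)[C@H](O[Si](C)(C)C(C)(C)C)CC[C@]2(C)[C@@H]1CC[C@](C)(O[Si](C)(C)C(C)(C)C)[C@H]2CCC(C)=C | intermediate
19 | (3R,5S,8S,9S,10R)-4,4,8,10-tetramethyl-9-(3-methylbut-3-enyl)decalin-3,8-diol | CC1(C)[C@H](O)CC[C@]2(C)[C@@H]1CC[C@](C)(O)[C@H]2CCC(C)=C | intermediate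
20 | (5S,8S,9S,10R)-8-hydroxy-4,4,8,10-tetramethyl-9-(3-methylbut-3-enyl)decalin-3-one | CC1(C)C(=O)CC[C@]2(C)[C@@H]1CC[C@](C)(O)[C@H]2CCC(C)=C | intermediate
21 | C2=C3 enol triflate of 20 | CC1(C)C(OS(=O)(=O)C(F)(F)F)=CC[C@]2(C)[C@@H]1CC[C@](C)(O)[C@H]2CCC(C)=C | intermediate
22 | (5S,8S,9S,10R)-3-bromo-4,4,8,10-tetramethyl-9-(3-methylbut-3-enyl)decal-2-en-8-ol | CC1(C)C(Br)=CC[C@]2(C)[C@@H]1CC[C@](C)(O)[C@H]2CCC(C)=C | intermediate
23 | 8-O-allyl ether of 22 | CC1(C)C(Br)=CC[C@]2(C)[C@@H]1CC[C@](C)(OCC=C)[C@H]2CCC(C)=C | intermediate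
24 | tricyclic oxocene, (13Z)-alkene, C2=C3 bromoalkene | CC1(C)C(Br)=CC[C@]2(C)[C@@H]1CC[C@]1(C)OC/C=C(C)\CC[C@@H]21 | intermediate
25 | (13S,14R)-13,14-epoxide of 24 | CC1(C)C(Br)=CC[C@]2(C)[C@@H]1CC[C@]1(C)OC[C@H]3O[C@@]3(C)CC[C@@H]21 | intermediate
26 | CNP0311742.1, (3R,5S,8S,9S,10R,13S,14R)-3-bromo-8,15:13,14-diepoxy-ent-labdane | CC1(C)[C@H](Br)CC[C@]2(C)[C@@H]1CC[C@]1(C)OC[C@H]3O[C@@]3(C)CC[C@@H]21 | target

**Totals and risks**

Total step count: 21. Longest linear sequence: 21 steps (1 → 26).

Steps most likely to fail: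

1. Step 10. The hindered termini may demand a temperature at which endo selectivity erodes (cis-fused isomer) or the trienal degrades before it cyclises. Fallback: the dienophile is changed to the ester. Ester 11 is cyclised with MeAlCl2 in CH2Cl2 at −78 → −20 °C (Lewis-acid-promoted intramolecular Diels–Alder reaction of a trienoate, which usually raises the endo preference) to the methyl ester cycloadduct F1. i-Bu2AlH then gives the primary alcohol F2, and Dess–Martin oxidation returns to the route at 14.

2. Step 6. The β,γ-double bond may migrate into conjugation with the ketone under the tin/palladium conditions, or transmetalation at the hindered alkenyl iodide may stall. Fallback: the diene is made by olefination instead of coupling. Setting out from aldehyde 8, a Wittig reaction with the ylide generated by n-BuLi (THF, −78 °C) from [(2Z)-3-(TBS-oxy)but-2-enyl]triphenylphosphonium triflate F3 gives dienol ether 11 directly, bypassing 9 and 10. F3 is prepared by phosphoniosilylation of but-3-en-2-one with PPh3 and TBSOTf. Any (8Z) isomer cannot reach the s-cis diene geometry and is separated.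

3. Step 20. The peracid may deliver oxygen to the wrong face of the ring alkene if the oxocene folds differently from the prediction. Fallback: the face is inverted through a halohydrin. Setting out from 24, NBS in aqueous THF gives the bromohydrin F4 (bromonium on the exposed face, water anti at the tertiary C13), and K2CO3 in MeOH closes the epoxide on the opposite face, returning to the route at 25.

**Further compounds**

F1 | step 10 | methyl ester cycloadduct (C9 CO2Me in place of CHO in 14) | CC1(C)[C@H](O[Si](C)(C)C(C)(C)C)CC[C@]2(C)[C@@H]1C=C[C@](C)(O[Si](C)(C)C(C)(C)C)[C@H]2C(=O)OC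
F2 | step 10 | primary alcohol (C9 CH2OH in place of CHO in 14) | CC1(C)[C@H](O[Si](C)(C)C(C)(C)C)CC[C@]2(C)[C@@H]1C=C[C@](C)(O[Si](C)(C)C(C)(C)C)[C@H]2CO
F3 | step 6 | [(2Z)-3-(TBS-oxy)but-2-enyl]triphenylphosphonium triflate | C/C(O[Si](C)(C)C(C)(C)C)=C/C[P+](c1ccccc1)(c1ccccc1)c1ccccc1.[O-]S(=O)(=O)C(F)(F)F
F4 | step 20 | 14-bromo-13-hydroxy bromohydrin of 24 | CC1(C)C(Br)=CC[C@]2(C)[C@@H]1CC[C@]1(C)OC[C@H](Br)[C@@](C)(O)CC[C@@H]21
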